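**Retrosynthetic overview**
- The target comes from removal of four MOM groups, preceded by Suzuki–Miyaura union of a 3-bromobutenolide with the ring A boronate (C3–aryl bond).
- The bromobutenolide with its quaternary C2 comes from an enantioselective dearomative C-benzylation of an achiral, fully substituted 2-silyloxyfuran with the ring B benzyl bromide; this is the only stereocentre-forming step.
- The silyloxyfuran comes from methyl pyruvate and methyl glyoxylate by crossed aldol–lactonisation, bromination, O-protection and silylative aromatisation.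
- The ring B bromide comes from 4-hydroxybenzaldehyde (ortho-C-prenylation); the ring A boronate comes from catechol (ortho-lithiation/prenylation, then C–H borylation).
- Ring order: the five-membered lactone is the only ring built (step 1); it is aromatised to the furan (step 3) and dearomatised in the key step (step 8). Both benzene rings are bought.

Assumption: methyl glyoxylate (freshly cracked monomer) and both enantiomers of the ammonium salt of step 8 are commercial; the enantiomer used is the one that gives the required configuration at the quaternary carbon, to be checked on the first run against the natural product.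

**Route**

Step 1
Reactants: 1 methyl pyruvate; 2 methyl glyoxylate
Product: 4 racemic methyl 4-hydroxy-5-oxo-2,5-dihydrofuran-2-carboxylate, via aldol adduct 3 (not isolated)
Conditions: Et3N (10 mol%), CH2Cl2, 0 °C → rt, slow addition of 1 to 2 (1.2 equiv); then TsOH·H2O (5 mol%), toluene, 50 °C
Reagents that add atoms: none
Why: Amine-catalysed crossed aldol addition of the pyruvate enol to the far more electrophilic glyoxylate aldehyde, then γ-lactonisation onto the keto-ester and enolisation (isotetronic acid synthesis); the centre formed is racemic and is erased in step 3.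

Step 2
Reactants: 4 racemic methyl 4-hydroxy-5-oxo-2,5-dihydrofuran-2-carboxylate
Product: 5 racemic methyl 3-bromo-4-hydroxy-5-oxo-2,5-dihydrofuran-2-carboxylate
Conditions: NBS (1.0 equiv), MeCN, 0 °C, dark
Reagents that add atoms: N-bromosuccinimide, O=C1CCC(=O)N1Br
Why: Electrophilic bromination of the enol at its only nucleophilic carbon (C3), followed by re-enolisation.

Step 3
Reactants: 5 racemic methyl 3-bromo-4-hydroxy-5-oxo-2,5-dihydrofuran-2-carboxylate
Product: 7 methyl 3-bromo-5-[(tert-butyldimethylsilyl)oxy]-4-(methoxymethoxy)furan-2-carboxylate, via MOM enol ether 6 (not isolated)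
Conditions: MOMCl (1.05 equiv), i-Pr2NEt (1.1 equiv), CH2Cl2, −20 °C; then Et3N (1.5 equiv), TBSOTf (1.2 equiv), −78 → 0 °C; non-aqueous work-up (pentane, filtration)
Reagents that add atoms: chloromethyl methyl ether, COCCl; tert-butyldimethylsilyl trifluoromethanesulfonate, CC(C)(C)[Si](C)(C)OS(=O)(=O)C(F)(F)F
Why: O-alkylation of the strongly acidic enol, then soft enolisation and O-silylation of the lactone (silyl dienol ether formation), driven by gain of furan aromaticity; this converts the racemate into one achiral aromatic furan.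

Step 4
Reactants: 8 4-hydroxybenzaldehyde; 9 prenyl bromide
Product: 10 4-hydroxy-3-(3-methylbut-2-en-1-yl)benzaldehyde
Conditions: KOH (aq, 1.1 equiv), rt; chromatographic removal of the O-prenyl ether
Reagents that add atoms: none
Why: Ortho-C-alkylation of an ambident phenoxide in water, where hydrogen bonding at oxygen favours carbon attack and the para position is blocked; modest yield is accepted for a one-step entry.

Step 5
Reactants: 10 4-hydroxy-3-(3-methylbut-2-en-1-yl)benzaldehyde
Product: 11 4-(methoxymethoxy)-3-(3-methylbut-2-en-1-yl)benzaldehyde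
Conditions: MOMCl, i-Pr2NEt, CH2Cl2, 0 °C → rt
Reagents that add atoms: chloromethyl methyl ether, COCCl
Why: Williamson-type protection of the phenol as a base- and fluoride-stable acetal.

Step 6
Reactants: 11 4-(methoxymethoxy)-3-(3-methylbut-2-en-1-yl)benzaldehyde
Product: 12 [4-(methoxymethoxy)-3-(3-methylbut-2-en-1-yl)phenyl]methanol
Conditions: NaBH4, MeOH, 0 °C
Reagents that add atoms: none
Why: Chemoselective hydride reduction of the aldehyde; alkene and acetal are inert.

Step 7
Reactants: 12 [4-(methoxymethoxy)-3-(3-methylbut-2-en-1-yl)phenyl]methanol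
Product: 13 4-(bromomethyl)-1-(methoxymethoxy)-2-(3-methylbut-2-en-1-yl)benzene
Conditions: CBr4, PPh3, CH2Cl2, 0 °C; used at once
Reagents that add atoms: carbon tetrabromide, BrC(Br)(Br)Br
Why: Appel bromination under neutral conditions that spare the MOM acetal and the prenyl alkene.

Step 8
Reactants: 7 methyl 3-bromo-5-[(tert-butyldimethylsilyl)oxy]-4-(methoxymethoxy)furan-2-carboxylate; 13 4-(bromomethyl)-1-(methoxymethoxy)-2-(3-methylbut-2-en-1-yl)benzene
Product: 15 methyl (2S)-3-bromo-4-(methoxymethoxy)-2-{[4-(methoxymethoxy)-3-(3-methylbut-2-en-1-yl)phenyl]methyl}-5-oxo-2,5-dihydrofuran-2-carboxylate, via furan-2-olate 14 (not isolated)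
Conditions: 4,4-dibutyl-2,6-bis(3,4,5-trifluorophenyl)-4,5-dihydro-3H-dinaphtho[2,1-c:1',2'-e]azepinium bromide (5 mol%, of the handedness that delivers the 2S configuration of 15), CsF (1.5 equiv), 4 Å sieves, toluene, −40 → −20 °C
Reagents that add atoms: none
Why: Proposed new method: fluoride carried into toluene by the chiral ammonium cation removes the silyl group of aromatic furan 7 to give the 6π furan-2-olate 14 as a tight ion pair with the axially chiral cation, and SN2 attack of the ester-bearing ring carbon on benzyl bromide 13 from the unshielded face breaks the furan aromaticity and sets the quaternary centre (the other carbanionic carbon carries OMOM, and attack there would give up conjugation with the lactone carbonyl); the closest known reaction types are fluoride-triggered C-benzylation of silyl enol ethers, chiral ammonium fluoride Mukaiyama-type reactions and asymmetric phase-transfer benzylation of β-keto esters.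

Step 9
Reactants: 16 catechol
Product: 17 1,2-bis(methoxymethoxy)benzene
Conditions: MOMCl (2.4 equiv), i-Pr2NEt (3 equiv), CH2Cl2, 0 °C → rt
Reagents that add atoms: chloromethyl methyl ether, COCCl
Why: Double Williamson-type protection, which also installs the directing groups for step 10.

Step 10
Reactants: 17 1,2-bis(methoxymethoxy)benzene; 9 prenyl bromide
Product: 19 1,2-bis(methoxymethoxy)-3-(3-methylbut-2-en-1-yl)benzene, via aryllithium 18 (not isolated)
Conditions: n-BuLi (1.1 equiv), THF, 0 °C, 1 h; CuBr·SMe2 (10 mol%), then 9, −78 °C → rt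
Reagents that add atoms: none
Why: Directed ortho-metalation next to OMOM (both ortho sites are equivalent), then copper-catalysed SN2 allylation that gives the linear prenyl arene.

Step 11
Reactants: 19 1,2-bis(methoxymethoxy)-3-(3-methylbut-2-en-1-yl)benzene
Product: 20 2-[3,4-bis(methoxymethoxy)-5-(3-methylbut-2-en-1-yl)phenyl]-4,4,5,5-tetramethyl-1,3,2-dioxaborolane
Conditions: [Ir(OMe)(cod)]2 (1.5 mol%), 4,4'-di-tert-butyl-2,2'-bipyridine (3 mol%), B2pin2 (1.0 equiv), THF, 60 °C
Reagents that add atoms: bis(pinacolato)diboron, CC1(C)OB(OC1(C)C)B1OC(C)(C)C(C)(C)O1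
Why: Iridium-catalysed aromatic C–H borylation under steric control; the only C–H with no ortho substituent is the one meta to both OMOM-C1 and the prenyl group, which is the position needed.

Step 12
Reactants: 15 methyl (2S)-3-bromo-4-(methoxymethoxy)-2-{[4-(methoxymethoxy)-3-(3-methylbut-2-en-1-yl)phenyl]methyl}-5-oxo-2,5-dihydrofuran-2-carboxylate; 20 2-[3,4-bis(methoxymethoxy)-5-(3-methylbut-2-en-1-yl)phenyl]-4,4,5,5-tetramethyl-1,3,2-dioxaborolane
Product: 21 methyl (2R)-3-[3,4-bis(methoxymethoxy)-5-(3-methylbut-2-en-1-yl)phenyl]-4-(methoxymethoxy)-2-{[4-(methoxymethoxy)-3-(3-methylbut-2-en-1-yl)phenyl]methyl}-5-oxo-2,5-dihydrofuran-2-carboxylate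
Conditions: Pd(OAc)2 (5 mol%), 2-dicyclohexylphosphino-2',6'-dimethoxybiphenyl (10 mol%), K3PO4 (2 equiv), THF/H2O (10:1), 50 °C
Reagents that add atoms: none
Why: Suzuki–Miyaura coupling, with oxidative addition of zerovalent palladium into the activated β-bromobutenolide C–Br bond and a bulky biaryl phosphine to handle the fully substituted alkene; the quaternary centre is untouched, and its descriptor changes from S to R only because aryl replaces bromine in the priority order.

Step 13
Reactants: 21 methyl (2R)-3-[3,4-bis(methoxymethoxy)-5-(3-methylbut-2-en-1-yl)phenyl]-4-(methoxymethoxy)-2-{[4-(methoxymethoxy)-3-(3-methylbut-2-en-1-yl)phenyl]methyl}-5-oxo-2,5-dihydrofuran-2-carboxylate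
Product: 22 methyl (2R)-3-[3,4-dihydroxy-5-(3-methylbut-2-en-1-yl)phenyl]-4-hydroxy-2-{[4-hydroxy-3-(3-methylbut-2-en-1-yl)phenyl]methyl}-5-oxo-2,5-dihydrofuran-2-carboxylate (CNP0460191.2)
Conditions: HCl (1.25 M in MeOH), 30 °C, HPLC control; NaHCO3 quench
Reagents that add atoms: none
Why: Acid-catalysed transacetalisation of the four MOM acetals to methanol; mild anhydrous acid and short exposure limit cyclisation of the ortho-prenyl phenols to chromans, and the quaternary centre cannot epimerise.

**Compound list**

1 | methyl pyruvate | CC(=O)C(=O)OC | starting material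
2 | methyl glyoxylate | COC(=O)C=O | starting material
3 | dimethyl 4-hydroxy-2-oxopentanedioate (racemic aldol adduct) | COC(=O)C(O)CC(=O)C(=O)OC | intermediate
4 | methyl 4-hydroxy-5-oxo-2,5-dihydrofuran-2-carboxylate (racemic) | COC(=O)C1OC(=O)C(O)=C1 | intermediate
5 | methyl 3-bromo-4-hydroxy-5-oxo-2,5-dihydrofuran-2-carboxylate (racemic) | COC(=O)C1OC(=O)C(O)=C1Br | intermediate
6 | methyl 3-bromo-4-(methoxymethoxy)-5-oxo-2,5-dihydrofuran-2-carboxylate (racemic) | COC(=O)C1OC(=O)C(OCOC)=C1Br | intermediate
7 | methyl 3-bromo-5-[(tert-butyldimethylsilyl)oxy]-4-(methoxymethoxy)furan-2-carboxylate | COC(=O)c1oc(O[Si](C)(C)C(C)(C)C)c(OCOC)c1Br | intermediate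
8 | 4-hydroxybenzaldehyde | O=Cc1ccc(O)cc1 | starting material
9 | prenyl bromide (1-bromo-3-methylbut-2-ene) | CC(C)=CCBr | starting material
10 | 4-hydroxy-3-(3-methylbut-2-en-1-yl)benzaldehyde | O=Cc1ccc(O)c(CC=C(C)C)c1 | intermediate
11 | 4-(methoxymethoxy)-3-(3-methylbut-2-en-1-yl)benzaldehyde | O=Cc1ccc(OCOC)c(CC=C(C)C)c1 | intermediate
12 | [4-(methoxymethoxy)-3-(3-methylbut-2-en-1-yl)phenyl]methanol | OCc1ccc(OCOC)c(CC=C(C)C)c1 | intermediate
13 | 4-(bromomethyl)-1-(methoxymethoxy)-2-(3-methylbut-2-en-1-yl)benzene | BrCc1ccc(OCOC)c(CC=C(C)C)c1 | intermediate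
14 | cesium 4-bromo-5-(methoxycarbonyl)-3-(methoxymethoxy)furan-2-olate (paired with the catalyst cation in solution) | [Cs+].COC(=O)c1oc([O-])c(OCOC)c1Br | intermediate
15 | methyl (2S)-3-bromo-4-(methoxymethoxy)-2-{[4-(methoxymethoxy)-3-(3-methylbut-2-en-1-yl)phenyl]methyl}-5-oxo-2,5-dihydrofuran-2-carboxylate | COC(=O)[C@]1(Cc2ccc(OCOC)c(CC=C(C)C)c2)OC(=O)C(OCOC)=C1Br | intermediate
16 | catechol | Oc1ccccc1O | starting material
17 | 1,2-bis(methoxymethoxy)benzene | COCOc1ccccc1OCOC | intermediate
18 | [2,3-bis(methoxymethoxy)phenyl]lithium | [Li]c1cccc(OCOC)c1OCOC | intermediate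
19 | 1,2-bis(methoxymethoxy)-3-(3-methylbut-2-en-1-yl)benzene | COCOc1cccc(CC=C(C)C)c1OCOC | intermediate
20 | 2-[3,4-bis(methoxymethoxy)-5-(3-methylbut-2-en-1-yl)phenyl]-4,4,5,5-tetramethyl-1,3,2-dioxaborolane | COCOc1cc(B2OC(C)(C)C(C)(C)O2)cc(CC=C(C)C)c1OCOC | intermediate
21 | methyl (2R)-3-[3,4-bis(methoxymethoxy)-5-(3-methylbut-2-en-1-yl)phenyl]-4-(methoxymethoxy)-2-{[4-(methoxymethoxy)-3-(3-methylbut-2-en-1-yl)phenyl]methyl}-5-oxo-2,5-dihydrofuran-2-carboxylate | COC(=O)[C@]1(Cc2ccc(OCOC)c(CC=C(C)C)c2)OC(=O)C(OCOC)=C1c1cc(OCOC)c(OCOC)c(CC=C(C)C)c1 | intermediate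
22 | methyl (2R)-3-[3,4-dihydroxy-5-(3-methylbut-2-en-1-yl)phenyl]-4-hydroxy-2-{[4-hydroxy-3-(3-methylbut-2-en-1-yl)phenyl]methyl}-5-oxo-2,5-dihydrofuran-2-carboxylate | COC(=O)[C@]1(Cc2ccc(O)c(CC=C(C)C)c2)OC(=O)C(O)=C1c1cc(O)c(O)c(CC=C(C)C)c1 | target

**Step count and risks**

Total step count: 13. Longest linear sequence: 7 steps (steps 4, 5, 6, 7, 8, 12, 13, from 4-hydroxybenzaldehyde).

The three steps most likely to fail:

Step 8 is the main risk: the enantioselectivity is unproven, the sense of induction has to be checked, and the ambident furanolate could react at oxygen or at the OMOM-bearing carbon. The fallback replaces catalyst control by resolution; it sets out from 7 (with 13) and comes back at 15. Furan 7 is benzylated with 13 using the achiral fluoride source tetrabutylammonium difluorotriphenylsilicate in THF at −40 °C. This gives racemic methyl 3-bromo-4-(methoxymethoxy)-2-{[4-(methoxymethoxy)-3-(3-methylbut-2-en-1-yl)phenyl]methyl}-5-oxo-2,5-dihydrofuran-2-carboxylate F1, which is separated by preparative chromatography on a chiral stationary phase; the (2S) enantiomer is 15. The racemic run also confirms the site of alkylation before catalyst screening.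

Step 1 can suffer from pyruvate self-aldol and from a second addition of glyoxylate to the enol of the product. The fallback is a directed Mukaiyama aldol; it sets out from 1 and comes back at 4. Compound 1 is converted with Me3SiCl/Et3N into methyl 2-[(trimethylsilyl)oxy]prop-2-enoate F2, which is added to 2 with TiCl4 in CH2Cl2 at −78 °C. Methanolic acid work-up removes silicon and lactonises adduct 3 to 4.

Step 13 can fail through acid-induced cyclisation of the ortho-prenyl phenols to chromans. The fallback is a protecting-group exchange in place of Brønsted-acid cleavage; it sets out from 21 and comes back at 22. Compound 21 is treated with Me3SiOTf and 2,2'-bipyridyl in CH2Cl2 at 0 °C, which converts each MOM acetal into a silyl ether. This gives methyl (2R)-3-[3-(3-methylbut-2-en-1-yl)-4,5-bis(trimethylsilyloxy)phenyl]-2-{[3-(3-methylbut-2-en-1-yl)-4-(trimethylsilyloxy)phenyl]methyl}-5-oxo-4-(trimethylsilyloxy)-2,5-dihydrofuran-2-carboxylate F3; stirring with water at neutral pH hydrolyses the four silyl ethers to 22.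

**Further compounds**

F1 | step 8 | racemic methyl 3-bromo-4-(methoxymethoxy)-2-{[4-(methoxymethoxy)-3-(3-methylbut-2-en-1-yl)phenyl]methyl}-5-oxo-2,5-dihydrofuran-2-carboxylate | COC(=O)C1(Cc2ccc(OCOC)c(CC=C(C)C)c2)OC(=O)C(OCOC)=C1Br
F2 | step 1 | methyl 2-[(trimethylsilyl)oxy]prop-2-enoate | COC(=O)C(=C)O[Si](C)(C)C
F3 | step 13 | methyl (2R)-3-[3-(3-methylbut-2-en-1-yl)-4,5-bis(trimethylsilyloxy)phenyl]-2-{[3-(3-methylbut-2-en-1-yl)-4-(trimethylsilyloxy)phenyl]methyl}-5-oxo-4-(trimethylsilyloxy)-2,5-dihydrofuran-2-carboxylate | COC(=O)[C@]1(Cc2ccc(O[Si](C)(C)C)c(CC=C(C)C)c2)OC(=O)C(O[Si](C)(C)C)=C1c1cc(O[Si](C)(C)C)c(O[Si](C)(C)C)c(CC=C(C)C)c1
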